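## Structural features

9-Acetylisoobtusol is a chamigrene-type spiro[5.5]undecane in which ring A (C1–C6) and ring B (C6–C11) share only the quaternary carbon C6. Ring A carries an exocyclic methylene on C1 (C12), an acetate on C3, a secondary bromide on C4 and a gem-dimethyl group on C5. Ring B carries a methyl group and a tertiary bromide on C9 and a secondary chloride on C10. C6 lies between two fully substituted carbons (C1 and C5), so every bond to it is neopentyl-like. It is also the only link through which configuration can pass between the two pairs of neighbouring stereocentres, C3/C4 (acetate and bromine cis) and C9/C10 (bromine and chlorine trans). The fragile groups are the tertiary bromide anti to chlorine (ionisation, elimination, reductive loss of both halogens), the 1,1-disubstituted alkene (acid adds to it or moves it into the ring) and the beta-bromo acetate. The real difficulties are the congested spiro centre, the pair of different halogens in ring B (bromine tertiary, chlorine secondary, the reverse of what BrCl addition to a C9=C10 alkene delivers) and the relay of configuration from C6 into ring A, where bromination must find C4 and not C2. The key step uses the fact that C9 and C10 are adjacent heteroatom-bearing carbons: a C9 methyl ketone and a C10 aldehyde, both hanging from C6, are coupled reductively to close ring B as a cis-diol, whose oxygens are then exchanged one at a time.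

## Logic of the disconnections

33 to 30. The exocyclic alkene is the most acid-sensitive group and is unveiled last. Retrosynthetically the C2–H bond is cut and the double bond moved from C1=C12 to C1=C2, with a hydroxyl on C12. The gain is that C2 is sp2 in all earlier intermediates and cannot compete in enolate chemistry at C3/C4. The forward step must be a neutral, regiospecific reductive 1,3-transposition that tolerates two bromides, a chloride and an acetate.

30 to 27 (through 29 and 28). The acetyl C–O bond, the benzyl ether and the C3–H bond are cut, leading to an alpha-bromo enone. The gain is that the cis bromohydrin is reduced to one stereocentre (C4) plus a hydride addition directed by it. The forward reduction must deliver hydride anti to the C–Br bond.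

27 to 25. The C4–Br bond is cut. In 25 the ketone can enolise only toward C4 (C2 is vinylic), so the site of bromination is unambiguous. A 3-ketone carrying the C1 methylene would enolise toward the doubly activated C2, which is why bromination is not done at that stage. The forward step must select the C4 face that is cis to C11.

25 to 19 and 22 (through 24). The C1–C12 bond is cut and the oxygen returned from C3 to C1. One 1,2-addition followed by an oxidative allylic transposition supplies C12, the C3 oxygen and the C1=C2 alkene together. The forward addition must succeed at a carbonyl flanked by the spiro carbon. 22 is cut at its ether C–O bond to 20 and 21.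

19 to 17. The C2=C3 unsaturation is removed. The ketone of 17 has hydrogens only on C2, so dehydrogenation is regiospecific.

17 to 12 (through 16 and 14). The C9–Br and C10–Cl bonds are traced to C–O bonds. The cis-diol allows chloride to enter C10 with inversion through a cyclic sulfate, and bromide to enter C9 with retention through participation of that chlorine. This is placed before all ring A work because its reagents (RuO4, HBr-type ionisation) would destroy an alkene or an allylic ester. The demand is that both halides survive the later steps, which are therefore kept cold or neutral.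

12 to 11. The C9–C10 bond is cut. One reductive coupling closes ring B and sets both carbinol centres from C6. The forward step needs the aldehyde to react before either ketone and the closure to give the cis-diol on the C5 face.

11 to 9. The two carbonyl groups are traced to a vinyl and an isopropenyl terminus, which are inert to enolate and palladium chemistry. The forward step is a double ozonolysis.

9 to 8. The C6–C11 bond is cut. The quaternary stereocentre is made by decarboxylative asymmetric allylation of a regiodefined enol carbonate, with the catalyst setting C6. The forward step must work at an enolate carbon next to a quaternary carbon.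

8 to 5 and 6. One C5–CH3 bond and the carbonate O–C bond are cut. Conjugate methylation builds the gem-dimethyl carbon and gives the tetrasubstituted enolate needed for O-acylation.

5 to 1 and 2. The bond between the ring carbon and the side chain is cut and the ester restored, which leads to the regioselective C3 alkylation of 1 followed by decarboxylation.

## Other disconnections considered

Alternative 1: The cut is C6–C7, made by reconnecting C9 to C12, so the spirocycle is seen as the ring-opened isomer of a fused bicycle. The precursor is the tertiary allylic alcohol A1: ring A is joined through a tetrasubstituted C1=C6 alkene to a second six-membered ring C1–C12–C9–C10–C11–C6, with hydroxyl and vinyl on C9, a 4-methoxybenzyl ether on C10 and a dioxolane on C3. KH with 18-crown-6 would form the C9 alkoxide, and the anionic oxy-Cope shift would join the vinyl terminus C7 to C6 while C9–C12 breaks. Protonation would give the spiro ketone A2 with the C1 methylene and a C9 ketone in place.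
- In favour: the quaternary centre is made by an intramolecular sigmatropic shift that the alkoxide accelerates and makes irreversible, which tolerates congestion better than an intermolecular allylation. C6 is fixed by the face on which the vinyl group sits in A1 (cis to the C10 ether), so no asymmetric catalysis is needed at the congested carbon. On this point it is the better plan. Ring A also emerges with C12 and the C3 oxygen in place, a second point in its favour.
- Against: the vinyl group must reach across its own ring, which forces a boat-like transition state onto a tetrasubstituted alkene terminus. A1, with two stereocentres and a fully substituted ring-fusion alkene, is itself a multistep target. C9 arrives as a ketone, so the tertiary carbinol needed for the bromide would require a face-selective methyl addition that the pinacol closure provides directly. The acid-labile C1 methylene is present before the ionising bromination at C9 and before bromination at C4, where a 3-ketone with a C1 methylene would enolise toward C2.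
- Comparison: the C10 oxygen-to-chlorine exchange would be the same in both plans, so they are equal there. The alternative is stronger at C6 and weaker in the order of events afterwards. The step count would be comparable once A1 is costed.

Alternative 2: The cut is C1–C6. The precursor is the vinyl bromide A3, in which a 2-bromoallyl chain carrying the C3 dioxolane and the C5 gem-dimethyl group hangs from C6 of a cyclohexene whose allylic carbon C10 bears a silyl ether. Pd(OAc)2, PPh3 and Ag2CO3 would bring about oxidative addition into the C1–Br bond, 6-exo insertion of the vinylpalladium across C6=C11 and beta-hydride elimination toward C10, leaving the silyl enol ether A4.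
- In favour: intramolecular Heck closure is one of the most dependable ways to make a quaternary spiro carbon. The neopentyl alkylpalladium has only the C10 hydrogen available, so the position of the new double bond is defined, and the gem-dimethyl group in the tether helps closure. In robustness of the quaternary-centre step this is probably the better plan, and it is convergent.
- Against: the C6 configuration rests on induction from a single allylic silyloxy group, and that stereocentre is consumed in the same step. Ring B comes out without the C9 methyl group or any C9 heteroatom, so C9 and C10 would have to be built afterwards from the enol ether with new selectivity questions. The exocyclic alkene is again present through all ring B halogenation.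
- Comparison: both plans rest on well-understood mechanisms. The alternative spends fewer steps on ring A and more on ring B, so the total would be similar or longer. On control of C9/C10 the chosen plan is better; on construction of C6 the alternative is at least its equal.

Alternative 3: Two bonds of ring B are cut, C7–C8 and C9–C10. This leads to the achiral spiro cyclobutanone A5 (ring A with its methylene, dioxolane and gem-dimethyl group, spiro-fused at C6 to a cyclobutanone whose carbonyl is C10) and 1-(trimethylsilyl)propyne A6. With Ni(cod)2 and a chiral phosphine, oxidative cyclisation of the carbonyl and the alkyne on zerovalent nickel, beta-carbon elimination of one of the two enantiotopic C10–CH2 bonds and reductive elimination would give the cyclohexenone A7.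
- In favour: the quaternary carbon is made earlier and without stereochemistry, and the catalyst only has to choose between two ring bonds. The most congested stereocentre is thus set by desymmetrisation and not by bond formation at a neopentyl carbon. The step is convergent, brings in the C9 methyl group with three ring B carbons and leaves C10 oxidised. In convergence and in the ease of building C6 it is the equal or the better of the chosen plan.
- Against: the two bonds the catalyst must tell apart differ only through the remote difference between C1 and C5, so high selectivity next to so crowded a carbon is uncertain. A7 still needs protodesilylation. C9 is an sp2 carbon without a heteroatom, so the tertiary bromide would have to come from Markovnikov addition of HBr to the C8=C9 alkene after reduction and chlorination at C10, in the presence of the acid-sensitive C1 methylene. The C9/C10 relationship would then depend on two separate steps and not on one chelated closure.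
- Comparison: the alternative has less precedent on this substrate class. It could reach the spirocycle in fewer steps, but its halogenation endgame is less secure.

Key step: step 6

Remarks on the chemistry (assumptions):
- Locants: ring A is C1–C6 (C12 is the extra carbon on C1), ring B is C6–C11. The spiro[5.5]undecane names below use these locants.
- The sense of induction of the phosphinooxazoline ligand in step 4 is taken from simple 2-alkylcyclohexanone allyl enol carbonates. If it proves opposite, the other ligand enantiomer is used.
- (Tributylstannyl)methanol 20 is taken as a commercial reagent.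
- The configurations of 11 and 12 were checked against 33: both oxygens of 12 lie on the C5 face, and inversion at C10 plus retention at C9 give the trans bromide/chloride of 33.
- The C6 descriptor changes from S to R at step 14 only because bromine on C4 changes the priority order; the centre is untouched.
- 11 keeps its ring A ketone unprotected, because that ketone is the later handle for ring A and could only form a four-membered ring with the C10 ketyl. 11 is used crude because of its aldol-prone dicarbonyl relationships.

## Route

Step 1
Reactants: 1 ethyl 2-methyl-4-oxocyclohex-2-ene-1-carboxylate (Hagemann's ester); 2 4-bromo-2-methylbut-1-ene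
Product: 3 ethyl 2-methyl-3-(3-methylbut-3-en-1-yl)-4-oxocyclohex-2-ene-1-carboxylate (racemic)
Conditions: NaOEt, EtOH, 25 °C; then 2, NaI (cat.), reflux
Reagents that add atoms: none
Why: The extended enolate of this vinylogous beta-keto ester alkylates at C3, between the ketone and the alkene (the classical regiochemistry of Hagemann's ester). The stabilised, weakly basic enolate favours substitution over elimination of the homoallylic bromide.

Step 2
Reactants: 3 ethyl 2-methyl-3-(3-methylbut-3-en-1-yl)-4-oxocyclohex-2-ene-1-carboxylate
Product: 5 3-methyl-2-(3-methylbut-3-en-1-yl)cyclohex-2-en-1-one, via carboxylic acid 4 (not isolated)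
Conditions: KOH, EtOH/H2O, reflux; then aq. HCl to pH 3, 50 °C
Reagents that add atoms: none
Why: Saponification followed by decarboxylation of the vinylogous beta-keto acid through its dienol gives the 2,3-dialkyl enone. The mild acid spares the isopropenyl group.

Step 3
Reactants: 5 3-methyl-2-(3-methylbut-3-en-1-yl)cyclohex-2-en-1-one; 6 allyl chloroformate
Product: 8 allyl 3,3-dimethyl-2-(3-methylbut-3-en-1-yl)cyclohex-1-en-1-yl carbonate, via lithium enolate 7 (not isolated)
Conditions: Me2CuLi, Et2O, −20 → 0 °C; then 6, THF, −78 → 0 °C
Reagents that add atoms: lithium dimethylcuprate, [Li+].C[Cu-]C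
Why: Cuprate conjugate addition to the beta,beta-disubstituted enone builds the gem-dimethyl carbon and leaves a regiodefined tetrasubstituted enolate. Chloroformates acylate such enolates on oxygen, more so here because the carbon terminus is hindered.

Step 4
Reactants: 8 allyl 3,3-dimethyl-2-(3-methylbut-3-en-1-yl)cyclohex-1-en-1-yl carbonate
Product: 9 (S)-2-allyl-3,3-dimethyl-2-(3-methylbut-3-en-1-yl)cyclohexan-1-one
Conditions: Pd2(dba)3 (2.5 mol %), (R)-2-[2-(bis(4-(trifluoromethyl)phenyl)phosphino)-5-(trifluoromethyl)phenyl]-4-tert-butyl-4,5-dihydrooxazole (6 mol %), toluene, 30 °C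
Reagents that add atoms: none
Why: Decarboxylative asymmetric allylic alkylation (Tsuji allylation with a chiral phosphinooxazoline): oxidative addition of zerovalent palladium and loss of CO2 give an allylpalladium enolate that recombines only at the tetrasubstituted enolate carbon. The electron-poor ligand is the variant suited to enolates flanked by a quaternary carbon, and its (R) form is chosen by analogy so that C6 is formed as S.

Step 5
Reactants: 9 (S)-2-allyl-3,3-dimethyl-2-(3-methylbut-3-en-1-yl)cyclohexan-1-one
Product: 11 (S)-2-[2,2-dimethyl-6-oxo-1-(3-oxobutyl)cyclohexyl]acetaldehyde, via bis-ozonide 10 (not isolated)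
Conditions: O3, CH2Cl2, −78 °C; then Me2S, −78 → 25 °C
Reagents that add atoms: ozone, [O-][O+]=O
Why: Ozonolysis with reductive work-up cleaves the vinyl group to the C10 aldehyde and the isopropenyl group to the C9 methyl ketone. The quaternary centre cannot epimerise, and the product is used at once.

Step 6
Reactants: 11 (S)-2-[2,2-dimethyl-6-oxo-1-(3-oxobutyl)cyclohexyl]acetaldehyde
Product: 12 (6S,9S,10R)-9,10-dihydroxy-5,5,9-trimethylspiro[5.5]undecan-1-one
Conditions: SmI2 (2.5 equiv), THF, −78 → 0 °C, slow addition of 11; then aq. NH4Cl
Reagents that add atoms: none
Why: Electron transfer from divalent samarium to the aldehyde, the most easily reduced of the three carbonyls, gives a C10 ketyl that adds to the carbonyl carbon of the C9 methyl ketone; a second electron transfer and protonation give the diol. The closest known reaction type is the SmI2-mediated intramolecular pinacol coupling of 1,6-keto-aldehydes to cis-cyclohexane-1,2-diols. Ring B closes in a 6-exo-trig mode through the new C9–C10 bond. The cis relationship of the two new centres comes from both oxygens being held on one trivalent samarium during closure. Their face relative to C6 comes from a chair in which the bulky C5 is equatorial on the forming ring, the C9 methyl group is equatorial and the C10 oxygen is equatorial, so it is not syn-axial to C1; this places both oxygens on the C5 face (9S,10R). The step needs chemoselectivity among three carbonyls: six-ring closure onto C9 outruns any reaction at the C1 ketone, which is shielded by C6 and could only close a four-membered ring with the ketyl. Low temperature and slow addition keep simple reduction and aldol closure in check.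

Step 7
Reactants: 12 (6S,9S,10R)-9,10-dihydroxy-5,5,9-trimethylspiro[5.5]undecan-1-one
Product: 14 (6S,9S,10R)-5,5,9-trimethyl-1-oxospiro[5.5]undecane-9,10-diyl cyclic sulfate, via cyclic sulfite 13 (not isolated)
Conditions: SOCl2, Et3N, CH2Cl2, 0 °C; then RuCl3·3H2O (cat.), NaIO4, MeCN/H2O, 0 °C
Reagents that add atoms: thionyl chloride, O=S(Cl)Cl; sodium periodate, [Na+].[O-]I(=O)(=O)=O
Why: Cyclic sulfite formation from the cis-diol and ruthenium-catalysed oxidation give the cyclic sulfate, which activates both carbinol carbons without touching a stereocentre. The molecule has no alkene at this stage, so the oxidant meets only the inert ketone.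

Step 8
Reactants: 14 (6S,9S,10R)-5,5,9-trimethyl-1-oxospiro[5.5]undecane-9,10-diyl cyclic sulfate
Product: 16 (6S,9S,10S)-10-chloro-9-hydroxy-5,5,9-trimethylspiro[5.5]undecan-1-one, via lithium sulfate monoester 15 (not isolated)
Conditions: LiCl, DMF, 25 → 50 °C; then H2SO4 (cat.), H2O, THF, 25 °C
Reagents that add atoms: lithium chloride, [Li+].[Cl-]
Why: Cyclic sulfates open with halide like epoxides: chloride attacks the secondary carbon C10 with inversion (the trans-diaxial mode, Fürst–Plattner rule) and cannot attack tertiary C9. Acid then hydrolyses the tertiary sulfate monoester at sulfur, leaving chlorine trans to the C9 hydroxyl.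

Step 9
Reactants: 16 (6S,9S,10S)-10-chloro-9-hydroxy-5,5,9-trimethylspiro[5.5]undecan-1-one
Product: 17 (6S,9S,10S)-9-bromo-10-chloro-5,5,9-trimethylspiro[5.5]undecan-1-one
Conditions: Me3SiBr, CH2Cl2, −20 → 25 °C
Reagents that add atoms: bromotrimethylsilane, C[Si](C)(C)Br
Why: Me3SiBr converts tertiary alcohols into bromides by ionisation. The axial C10 chlorine is antiperiplanar to the leaving oxygen and bridges C9 from the lower face (neighbouring-group participation through a chloronium ion), so bromide opens at the tertiary carbon from the upper face. The result is overall retention at C9 and the trans-diaxial bromide/chloride.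

Step 10
Reactants: 17 (6S,9S,10S)-9-bromo-10-chloro-5,5,9-trimethylspiro[5.5]undecan-1-one
Product: 19 (6S,9S,10S)-9-bromo-10-chloro-5,5,9-trimethylspiro[5.5]undec-2-en-1-one, via silyl enol ether 18 (not isolated)
Conditions: LiN(i-Pr)2, Me3SiCl, THF, −78 °C; then Pd(OAc)2, MeCN, 25 °C
Reagents that add atoms: none
Why: Saegusa–Ito oxidation: the ketone can enolise only toward C2 because C6 is quaternary, and divalent palladium turns the silyl enol ether into the C2=C3 enone. Enolisation at −78 °C is far faster than loss of HBr from the tertiary bromide.

Step 11
Reactants: 20 (tributylstannyl)methanol; 21 4-methoxybenzyl chloride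
Product: 22 tributyl{[(4-methoxybenzyl)oxy]methyl}stannane
Conditions: NaH, n-Bu4NI (cat.), THF/DMF, 0 → 25 °C
Reagents that add atoms: none
Why: Williamson etherification of the primary stannylmethanol with a benzylic chloride.

Step 12
Reactants: 22 tributyl{[(4-methoxybenzyl)oxy]methyl}stannane; 19 (6S,9S,10S)-9-bromo-10-chloro-5,5,9-trimethylspiro[5.5]undec-2-en-1-one
Product: 24 (6S,9S,10S)-9-bromo-10-chloro-1-{[(4-methoxybenzyl)oxy]methyl}-5,5,9-trimethylspiro[5.5]undec-2-en-1-ol (both C1 epimers), via alkoxymethyllithium 23 (not isolated)
Conditions: n-BuLi, THF, −78 °C; then 19, −78 °C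
Reagents that add atoms: none
Why: Tin–lithium exchange gives an alpha-alkoxymethyllithium (a hydroxymethyl anion equivalent) that adds 1,2 to the enone carbonyl at −78 °C, faster than it attacks the alkyl halides. The new C1 centre forms as a mixture, which is irrelevant because C1 becomes sp2 in the next step.

Step 13
Reactants: 24 (6S,9S,10S)-9-bromo-10-chloro-1-{[(4-methoxybenzyl)oxy]methyl}-5,5,9-trimethylspiro[5.5]undec-2-en-1-ol
Product: 25 (6S,9S,10S)-9-bromo-10-chloro-1-{[(4-methoxybenzyl)oxy]methyl}-5,5,9-trimethylspiro[5.5]undec-1-en-3-one
Conditions: [C5H5NH][CrO3Cl] (pyridinium chlorochromate), 4 Å molecular sieves, CH2Cl2, 25 °C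
Reagents that add atoms: pyridinium chlorochromate, c1cc[nH+]cc1.[O-][Cr](=O)(=O)Cl
Why: Dauben–Babler oxidative transposition: the tertiary allylic chromate ester undergoes a [3,3] shift to C3 and is oxidised there. Oxygen moves from C1 to C3 and the alkene to C1=C2, so C2 is vinylic for the bromination.

Step 14
Reactants: 25 (6S,9S,10S)-9-bromo-10-chloro-1-{[(4-methoxybenzyl)oxy]methyl}-5,5,9-trimethylspiro[5.5]undec-1-en-3-one
Product: 27 (4R,6R,9S,10S)-4,9-dibromo-10-chloro-1-{[(4-methoxybenzyl)oxy]methyl}-5,5,9-trimethylspiro[5.5]undec-1-en-3-one, via silyl dienol ether 26 (not isolated)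
Conditions: LiN(i-Pr)2, Me3SiCl, THF, −78 °C; then N-bromosuccinimide, THF, −78 °C
Reagents that add atoms: N-bromosuccinimide, O=C1CCC(=O)N1Br
Why: Kinetic deprotonation of the enone can occur only at C4 (alpha-prime), and N-bromosuccinimide brominates the cross-conjugated silyl dienol ether there (alpha-prime halogenation of an enone through its 2-silyloxydiene). The axial C10 chlorine, syn to C1, pushes the C12 arm to the C7 side, so C11 is pseudoaxial on ring A; the electrophile then enters anti to the pseudoaxial C5 methyl group, on the C11 face, giving the 4R bromide. This is the kinetic axial epimer, so it is not equilibrated and is reduced without delay.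

Step 15
Reactants: 27 (4R,6R,9S,10S)-4,9-dibromo-10-chloro-1-{[(4-methoxybenzyl)oxy]methyl}-5,5,9-trimethylspiro[5.5]undec-1-en-3-one
Product: 28 (3S,4R,6R,9S,10S)-4,9-dibromo-10-chloro-1-{[(4-methoxybenzyl)oxy]methyl}-5,5,9-trimethylspiro[5.5]undec-1-en-3-ol
Conditions: i-Bu2AlH, CH2Cl2, −78 °C
Reagents that add atoms: none
Why: 1,2-Reduction of the enone carbonyl. Hydride adds anti to the adjacent C–Br bond (polar Felkin–Anh control, as in reductions of alpha-bromo ketones to cis-bromohydrins), which sets C3 as S, cis to bromine.

Step 16
Reactants: 28 (3S,4R,6R,9S,10S)-4,9-dibromo-10-chloro-1-{[(4-methoxybenzyl)oxy]methyl}-5,5,9-trimethylspiro[5.5]undec-1-en-3-ol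
Product: 29 (3S,4R,6R,9S,10S)-4,9-dibromo-10-chloro-1-{[(4-methoxybenzyl)oxy]methyl}-5,5,9-trimethylspiro[5.5]undec-1-en-3-yl acetate
Conditions: Ac2O, pyridine, 4-(dimethylamino)pyridine (cat.), CH2Cl2, 0 → 25 °C
Reagents that add atoms: acetic anhydride, CC(=O)OC(C)=O
Why: Acylation of the secondary alcohol under nucleophilic catalysis. A cis bromohydrin cannot close to an epoxide, so the mild base is tolerated.

Step 17
Reactants: 29 (3S,4R,6R,9S,10S)-4,9-dibromo-10-chloro-1-{[(4-methoxybenzyl)oxy]methyl}-5,5,9-trimethylspiro[5.5]undec-1-en-3-yl acetate
Product: 30 (3S,4R,6R,9S,10S)-4,9-dibromo-10-chloro-1-(hydroxymethyl)-5,5,9-trimethylspiro[5.5]undec-1-en-3-yl acetate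
Conditions: 2,3-dichloro-5,6-dicyano-1,4-benzoquinone, CH2Cl2/pH 7 buffer, 0 °C
Reagents that add atoms: none
Why: Oxidative cleavage of the 4-methoxybenzyl ether through its benzylic oxocarbenium ion. The neutral buffered medium spares both bromides, the chloride and the allylic acetate.

Step 18
Reactants: 30 (3S,4R,6R,9S,10S)-4,9-dibromo-10-chloro-1-(hydroxymethyl)-5,5,9-trimethylspiro[5.5]undec-1-en-3-yl acetate
Product: 33 (3S,4R,6R,9S,10S)-4,9-dibromo-10-chloro-5,5,9-trimethyl-1-methylidenespiro[5.5]undecan-3-yl acetate (9-acetylisoobtusol), via sulfonylhydrazine 31 (not isolated), via allylic diazene 32 (not isolated)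
Conditions: PPh3, diethyl azodicarboxylate, 2-nitrobenzenesulfonylhydrazide, THF, −30 °C; then 25 °C
Reagents that add atoms: none
Why: Myers reductive 1,3-transposition: Mitsunobu displacement of the primary allylic alcohol by the sulfonylhydrazide, loss of sulfinic acid on warming and retro-ene loss of N2 from the allylic diazene. Hydrogen is delivered to C2 and the alkene moves to C1=C12. No stereocentre is formed and the medium stays neutral.

## Compound list

1 | ethyl 2-methyl-4-oxocyclohex-2-ene-1-carboxylate (Hagemann's ester) | CCOC(=O)C1CCC(=O)C=C1C | starting material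
2 | 4-bromo-2-methylbut-1-ene | C=C(C)CCBr | starting material
3 | ethyl 2-methyl-3-(3-methylbut-3-en-1-yl)-4-oxocyclohex-2-ene-1-carboxylate (racemic) | CCOC(=O)C1CCC(=O)C(CCC(C)=C)=C1C | intermediate
4 | 2-methyl-3-(3-methylbut-3-en-1-yl)-4-oxocyclohex-2-ene-1-carboxylic acid (not isolated) | OC(=O)C1CCC(=O)C(CCC(C)=C)=C1C | intermediate
5 | 3-methyl-2-(3-methylbut-3-en-1-yl)cyclohex-2-en-1-one | CC1=C(CCC(C)=C)C(=O)CCC1 | intermediate
6 | allyl chloroformate | C=CCOC(=O)Cl | starting material
7 | lithium 3,3-dimethyl-2-(3-methylbut-3-en-1-yl)cyclohex-1-en-1-olate (not isolated) | [Li+].[O-]C1=C(CCC(C)=C)C(C)(C)CCC1 | intermediate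
8 | allyl 3,3-dimethyl-2-(3-methylbut-3-en-1-yl)cyclohex-1-en-1-yl carbonate | C=CCOC(=O)OC1=C(CCC(C)=C)C(C)(C)CCC1 | intermediate
9 | (S)-2-allyl-3,3-dimethyl-2-(3-methylbut-3-en-1-yl)cyclohexan-1-one | O=C1CCCC(C)(C)[C@@]1(CC=C)CCC(C)=C | intermediate
10 | bis(1,2,4-trioxolane) of 9, one ozonide at each alkene (not isolated) | O=C1CCCC(C)(C)[C@@]1(CC2OOCO2)CCC3(C)OOCO3 | intermediate
11 | (S)-2-[2,2-dimethyl-6-oxo-1-(3-oxobutyl)cyclohexyl]acetaldehyde (key-step precursor) | O=C1CCCC(C)(C)[C@@]1(CC=O)CCC(C)=O | intermediate
12 | (6S,9S,10R)-9,10-dihydroxy-5,5,9-trimethylspiro[5.5]undecan-1-one (key-step product; hydroxyls cis, on the C5 face) | O=C1CCCC(C)(C)[C@@]12CC[C@](C)(O)[C@H](O)C2 | intermediate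
13 | (6S,9S,10R)-cyclic sulfite of 12, both sulfur epimers (not isolated) | O=C1CCCC(C)(C)[C@@]12CC[C@](C)(OS(=O)O3)[C@H]3C2 | intermediate
14 | (6S,9S,10R)-5,5,9-trimethyl-1-oxospiro[5.5]undecane-9,10-diyl cyclic sulfate | O=C1CCCC(C)(C)[C@@]12CC[C@](C)(OS(=O)(=O)O3)[C@H]3C2 | intermediate
15 | lithium (6S,9S,10S)-10-chloro-5,5,9-trimethyl-1-oxospiro[5.5]undecan-9-yl sulfate (not isolated) | O=C1CCCC(C)(C)[C@@]12CC[C@](C)(OS(=O)(=O)[O-])[C@@H](Cl)C2.[Li+] | intermediate
16 | (6S,9S,10S)-10-chloro-9-hydroxy-5,5,9-trimethylspiro[5.5]undecan-1-one | O=C1CCCC(C)(C)[C@@]12CC[C@](C)(O)[C@@H](Cl)C2 | intermediate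
17 | (6S,9S,10S)-9-bromo-10-chloro-5,5,9-trimethylspiro[5.5]undecan-1-one | O=C1CCCC(C)(C)[C@@]12CC[C@](C)(Br)[C@@H](Cl)C2 | intermediate
18 | trimethylsilyl enol ether of 17, C1=C2 (not isolated) | C[Si](C)(C)OC1=CCCC(C)(C)[C@@]12CC[C@](C)(Br)[C@@H](Cl)C2 | intermediate
19 | (6S,9S,10S)-9-bromo-10-chloro-5,5,9-trimethylspiro[5.5]undec-2-en-1-one | O=C1C=CCC(C)(C)[C@@]12CC[C@](C)(Br)[C@@H](Cl)C2 | intermediate
20 | (tributylstannyl)methanol | OC[Sn](CCCC)(CCCC)CCCC | starting material
21 | 4-methoxybenzyl chloride | COc1ccc(CCl)cc1 | starting material
22 | tributyl{[(4-methoxybenzyl)oxy]methyl}stannane | COc1ccc(COC[Sn](CCCC)(CCCC)CCCC)cc1 | intermediate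
23 | [(4-methoxybenzyl)oxy]methyllithium (not isolated) | [Li]COCc1ccc(OC)cc1 | intermediate
24 | (6S,9S,10S)-9-bromo-10-chloro-1-{[(4-methoxybenzyl)oxy]methyl}-5,5,9-trimethylspiro[5.5]undec-2-en-1-ol, both C1 epimers | COc1ccc(COCC2(O)C=CCC(C)(C)[C@@]23CC[C@](C)(Br)[C@@H](Cl)C3)cc1 | intermediate
25 | (6S,9S,10S)-9-bromo-10-chloro-1-{[(4-methoxybenzyl)oxy]methyl}-5,5,9-trimethylspiro[5.5]undec-1-en-3-one | COc1ccc(COCC2=CC(=O)CC(C)(C)[C@@]23CC[C@](C)(Br)[C@@H](Cl)C3)cc1 | intermediate
26 | trimethylsilyl dienol ether of 25, enol ether C3=C4 (not isolated) | COc1ccc(COCC2=CC(O[Si](C)(C)C)=CC(C)(C)[C@@]23CC[C@](C)(Br)[C@@H](Cl)C3)cc1 | intermediate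
27 | (4R,6R,9S,10S)-4,9-dibromo-10-chloro-1-{[(4-methoxybenzyl)oxy]methyl}-5,5,9-trimethylspiro[5.5]undec-1-en-3-one | COc1ccc(COCC2=CC(=O)[C@H](Br)C(C)(C)[C@@]23CC[C@](C)(Br)[C@@H](Cl)C3)cc1 | intermediate
28 | (3S,4R,6R,9S,10S)-4,9-dibromo-10-chloro-1-{[(4-methoxybenzyl)oxy]methyl}-5,5,9-trimethylspiro[5.5]undec-1-en-3-ol | COc1ccc(COCC2=C[C@H](O)[C@H](Br)C(C)(C)[C@@]23CC[C@](C)(Br)[C@@H](Cl)C3)cc1 | intermediate
29 | (3S,4R,6R,9S,10S)-4,9-dibromo-10-chloro-1-{[(4-methoxybenzyl)oxy]methyl}-5,5,9-trimethylspiro[5.5]undec-1-en-3-yl acetate | COc1ccc(COCC2=C[C@H](OC(C)=O)[C@H](Br)C(C)(C)[C@@]23CC[C@](C)(Br)[C@@H](Cl)C3)cc1 | intermediate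
30 | (3S,4R,6R,9S,10S)-4,9-dibromo-10-chloro-1-(hydroxymethyl)-5,5,9-trimethylspiro[5.5]undec-1-en-3-yl acetate | OCC1=C[C@H](OC(C)=O)[C@H](Br)C(C)(C)[C@@]12CC[C@](C)(Br)[C@@H](Cl)C2 | intermediate
31 | N-(2-nitrobenzenesulfonyl)-N-(C12-alkyl)hydrazine from 30 (not isolated) | NN(CC1=C[C@H](OC(C)=O)[C@H](Br)C(C)(C)[C@@]12CC[C@](C)(Br)[C@@H](Cl)C2)S(=O)(=O)c3ccccc3[N+](=O)[O-] | intermediate
32 | allylic diazene at C12 from 31 (not isolated) | N=NCC1=C[C@H](OC(C)=O)[C@H](Br)C(C)(C)[C@@]12CC[C@](C)(Br)[C@@H](Cl)C2 | intermediate
33 | (3S,4R,6R,9S,10S)-4,9-dibromo-10-chloro-5,5,9-trimethyl-1-methylidenespiro[5.5]undecan-3-yl acetate (9-acetylisoobtusol) | C=C1C[C@H](OC(C)=O)[C@H](Br)C(C)(C)[C@@]12CC[C@](C)(Br)[C@@H](Cl)C2 | target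

## Step count and least certain steps

Total: 18 steps. Longest linear sequence: 17 steps (steps 1–10 and 12–18); step 11 is a one-step branch.

Step 6 (key step). The most likely failure is reduction of the aldehyde to the primary alcohol or an aldol closure before C–C coupling, together with incomplete discrimination between the two cis-diols, because the chair preference that relays C6 rests on modest 1,3-diaxial differences. Fallback: from 11, a reductive carbonyl olefination with low-valent titanium (TiCl3(DME)1.5, Zn–Cu couple, DME, reflux, high dilution) joins the same two carbons as the alkene (S)-5,5,9-trimethylspiro[5.5]undec-9-en-1-one F1. Catalytic OsO4 with N-methylmorpholine N-oxide should then add both hydroxyls from the ring B face opposite the pseudoaxial C1, returning to the route at 12.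

Step 14. The most likely failure is poor or reversed facial selectivity at C4, or epimerisation of the axial bromide to the equatorial one. The bias comes only from the remote C10 chlorine acting through the ring A conformation, and the thermodynamic preference runs the other way. Fallback: from 25, brominate without face control (through 26) to the mixture of 27 and its C4 epimer (4S,6R,9S,10S)-4,9-dibromo-10-chloro-1-{[(4-methoxybenzyl)oxy]methyl}-5,5,9-trimethylspiro[5.5]undec-1-en-3-one F2. Reduce the mixture with an NADPH-dependent ketoreductase chosen from a panel for 3S selectivity (pH 7–8 buffer, DMSO cosolvent, isopropanol for cofactor recycling), under which the bromoketone epimerises through its enol. Catalyst control with dynamic kinetic resolution then replaces substrate control, returning at 28.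

Step 9. The most likely failure is proton loss from the tertiary cation (elimination to allylic or vinylic chlorides) and erosion of configuration at C9 if the chlorine bridges only weakly, since chlorine is a modest neighbouring group and the beta-chlorine slows ionisation. Fallback: from 16, dehydrate deliberately with Burgess reagent to the allylic chlorides (6S,10S)-10-chloro-5,5-dimethyl-9-methylidenespiro[5.5]undecan-1-one F3 and (6S,10S)-10-chloro-5,5,9-trimethylspiro[5.5]undec-8-en-1-one F4. Then add anhydrous HBr in CH2Cl2 at −40 °C (Markovnikov hydrobromination; both alkenes give the same chlorine-bridged tertiary cation, opened by bromide anti to chlorine), returning at 17.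

Step 8. The most likely failure is slow displacement, because chloride must enter C10 along the axial line that is syn to C1, so ionisation or elimination at the tertiary sulfate can compete. Fallback: from 12, triflate the secondary hydroxyl selectively (Tf2O, pyridine, CH2Cl2, −78 °C; the tertiary hydroxyl stays free) to (6S,9S,10R)-9-hydroxy-5,5,9-trimethyl-1-oxospiro[5.5]undecan-10-yl trifluoromethanesulfonate F5. Displace with n-Bu4NCl in toluene at 0 °C with inversion, returning at 16. This replaces the ring-locked cyclic sulfate by a more reactive, conformationally freer leaving group and avoids the tertiary sulfate ester.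

Step 4. The most likely failure is sluggish recombination and eroded enantioselectivity at an enolate carbon flanked by a quaternary carbon; the sense of induction is also an assumption. Fallback: from 8, run the decarboxylative allylation with achiral Pd(PPh3)4 to the racemate of 9 with its enantiomer (R)-2-allyl-3,3-dimethyl-2-(3-methylbut-3-en-1-yl)cyclohexan-1-one F6. Separate the enantiomers by preparative chromatography on a chiral stationary phase, returning at 9.

## Further compounds

F1 | step 6 | (S)-5,5,9-trimethylspiro[5.5]undec-9-en-1-one | O=C1CCCC(C)(C)[C@@]12CCC(C)=CC2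
F2 | step 14 | (4S,6R,9S,10S)-4,9-dibromo-10-chloro-1-{[(4-methoxybenzyl)oxy]methyl}-5,5,9-trimethylspiro[5.5]undec-1-en-3-one | COc1ccc(COCC2=CC(=O)[C@@H](Br)C(C)(C)[C@@]23CC[C@](C)(Br)[C@@H](Cl)C3)cc1
F3 | step 9 | (6S,10S)-10-chloro-5,5-dimethyl-9-methylidenespiro[5.5]undecan-1-one | O=C1CCCC(C)(C)[C@@]12CCC(=C)[C@@H](Cl)C2
F4 | step 9 | (6S,10S)-10-chloro-5,5,9-trimethylspiro[5.5]undec-8-en-1-one | O=C1CCCC(C)(C)[C@@]12CC=C(C)[C@@H](Cl)C2
F5 | step 8 | (6S,9S,10R)-9-hydroxy-5,5,9-trimethyl-1-oxospiro[5.5]undecan-10-yl trifluoromethanesulfonate | O=C1CCCC(C)(C)[C@@]12CC[C@](C)(O)[C@H](OS(=O)(=O)C(F)(F)F)C2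
F6 | step 4 | (R)-2-allyl-3,3-dimethyl-2-(3-methylbut-3-en-1-yl)cyclohexan-1-one | O=C1CCCC(C)(C)[C@]1(CC=C)CCC(C)=C
A1 | alternative 1 | fused bicyclic tertiary allylic alcohol (C1=C6 ring-fusion alkene; C9 hydroxyl and vinyl; C10 4-methoxybenzyl ether cis to vinyl; C3 dioxolane; C5 gem-dimethyl) | C=C[C@@]1(O)CC2=C(C[C@H]1OCc3ccc(OC)cc3)C(C)(C)CC4(C2)OCCO4
A2 | alternative 1 | spiro C9 ketone with C10 4-methoxybenzyl ether, C1 methylene and C3 dioxolane | C=C1CC2(OCCO2)CC(C)(C)[C@@]13CCC(=O)[C@H](OCc4ccc(OC)cc4)C3
A3 | alternative 2 | vinyl bromide tethered to a cyclohexene bearing a C10 tert-butyldimethylsilyl ether (C3 dioxolane, C5 gem-dimethyl, C6=C11 alkene) | C=C(Br)CC1(OCCO1)CC(C)(C)C2=C[C@@H](O[Si](C)(C)C(C)(C)C)CCC2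
A4 | alternative 2 | spiro diene with C1 methylene and C10 silyl enol ether | C=C1CC2(OCCO2)CC(C)(C)[C@@]13CCCC(O[Si](C)(C)C(C)(C)C)=C3
A5 | alternative 3 | achiral spiro cyclobutanone (ring A with C1 methylene, C3 dioxolane, C5 gem-dimethyl; four-membered ring C6–C7–C10(=O)–C11) | C=C1CC2(OCCO2)CC(C)(C)C13CC(=O)C3
A6 | alternative 3 | 1-(trimethylsilyl)propyne | CC#C[Si](C)(C)C
A7 | alternative 3 | spiro ring B enone with C10 ketone, C9 methyl and C8 trimethylsilyl | C=C1CC2(OCCO2)CC(C)(C)[C@@]13CC([Si](C)(C)C)=C(C)C(=O)C3
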